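All runs are simulated for substances that don't exist; noise was put on by code.

I began with the easy step: the percentages of substrates and products in this closed flask add up to 100, so the right-handed substrate, which was not read, came out by difference at 41.8% at 15.0 s, with the scatter of the readings.

- theta: left-handed substrate 0.010 M; right-handed substrate 0.010 M; partner 0.030 M; protic impurity 2 mM; catalyst 6.2 µM; added ligand 7.9 µM; the very flask that is asked about, followed so far
- flask: left-handed substrate 0.010 M; partner 0.0300 M; protic impurity 2.00 mM; catalyst 6.2 µM; added ligand 7.9 µM; right-handed substrate 0.010 M; time 3.0 min

- theta (time / s: left-handed product / %, right-handed product / %, left-handed substrate / %): 10.0: 23.8, 5.9, 25.9; 15.0: 30.9, 7.9, 19.4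

(standard deviation of a reading: 0.5 percentage points)

- catalyst is single-handed; left-handed substrate and right-handed substrate are mirror images of each other, charged as a racemate, each of them at the stated concentration
- an excess is the difference of the two amounts in percent of their sum
- an excess is below zero if the other one leads

- excess of left-handed product over right-handed product in the product at 20 s
- excess of left-handed product over right-handed product in the product at 3.0 min
- part of the left-handed substrate and right-handed substrate charged together that has reacted at 3.0 min

That reading gave the right-handed substrate a pseudo-first-order constant of 0.0119 s⁻¹, at a mean partner of 26.1 mM. The left-handed substrate fell 5.29 times as far in logarithm, and I took that reading as the selectivity factor.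

I assumed the rate follows partner, and I replaced the partner curve by its mean. Subtracting the charges of left-handed substrate and protic impurity from the charge of partner gave me a level of 18.0 mM. A first pass at that level gave 1.48, which put my estimate for the end of the partner curve at 10.3 mM. Taking the mean of those two partner levels, I reckoned 1.16. This is the dose, the natural logarithm of the right-handed substrate's charge over what remains of it at the asked time.

So I expected 31.3% of that charge to remain and the left-handed substrate to be down to 0.107% of the total. With each product staying as made, that meant 84.3% reacted and an excess of 18.6%. One number holds the catalyst unchanged, though, and the readings test that for just 15.0 s, while added ligand was charged at 1.27 to one against catalyst.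

The forecast, a reckoning separate from mine, gave excesses of 55.7% at 20 s and 17% at 3.0 min, with 85% reacted, and cautioned: “Any catalyst death would lower conversion and raise excess.”

The flask gave excesses of 55.4% at 20 s and 11.9% at 3.0 min, with 75.5% reacted.

    partner + catalyst + left-handed substrate → catalyst + left-handed product (k = 4.38 × 10⁵ L² mol⁻² s⁻¹)
    partner + catalyst + right-handed substrate → catalyst + right-handed product (k = 73400 L² mol⁻² s⁻¹)
    left-handed product ⇌ right-handed product (k = 0.00229 s⁻¹)
    partner + protic impurity → quenched reagent (k = 1.05 L mol⁻¹ s⁻¹)
    catalyst + added ligand ⇌ idle complex (K = 1.70 × 10⁶ L mol⁻¹, k = 1520 L mol⁻¹ s⁻¹)

The flask's dose, read from the 48% of right-handed substrate left at 3.0 min, was 0.738, smaller than my 1.16. By then free catalyst stood at 30.9% and idle complex at 69.1%. I scaled that dose in proportion to the catalyst charged to a neighbouring flask, the same except for 2.5 × 10⁻⁶ M of catalyst, which gave 0.297 and 74.3% of the right-handed substrate's charge left. That neighbouring flask kept 72%.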